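## Retrosynthetic overview

- The target is reached by cleaving all 24 methyl ethers of its permethyl ether; ring A is attached last, by adding the hindered ring B C1 hydroxyl to 3,5-dimethoxybenzyne.
- The strategy rests on ring B: its oxygens at C1 and C4 are para, so it is a hydroquinone (a quinone at the oxidised level), and C2 and C6 carry two different crowded aryloxy groups (ring C with ring D and two E–F arms at C2; one E–F arm at C6). Cutting ring B C2–O and C6–O gives 2,6-dichloro-1,4-benzoquinone, the hexameric C–D–(E–F)2 phenol and the E–F biaryl phenol.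
- The hexameric phenol comes from the ring D phenol and a 4-benzyloxy-3,5-dimethoxyphenyl iodonium salt (ring C–O–ring D bond), then debenzylation. Ring D is the same dichloroquinone used symmetrically with two biaryl phenols, then reduced and mono-methylated.
- The biaryl phenol comes from hexamethoxybiphenyl (lithiation, borylation, oxidation), itself from Negishi coupling of 2-iodo-1,3,5-trimethoxybenzene with the arylzinc chloride made from 1,3,5-trimethoxybenzene.
- No ring is constructed: all benzene rings are bought and joined in the order E–F, D, C, B, A.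

Key step: step 11

Assumption: the target has no stereocentre and rotation about its biaryl and diaryl ether axes is taken as free (each E–F axis carries a symmetrical ring F), so no stereocontrol is planned; all phenolic oxygens are carried as methyl ethers to the last step.

Shorthand used in names: "EF-oxy" = 2,4,6-trimethoxy-3-(2,4,6-trimethoxyphenyl)phenoxy; "CDEF-oxy" = 2,6-dimethoxy-4-[4-methoxy-2,6-bis(EF-oxy)phenoxy]phenoxy.

## Route

Step 1
Reactants: 1 2-iodo-1,3,5-trimethoxybenzene; 2 1,3,5-trimethoxybenzene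
Product: 5 2,2',4,4',6,6'-hexamethoxybiphenyl, via 2,4,6-trimethoxyphenyllithium 3 (not isolated), via (2,4,6-trimethoxyphenyl)zinc chloride 4 (not isolated)
Conditions: 2, n-BuLi, THF, 0 °C → rt; ZnCl2, THF, 0 °C → rt; then 1, Pd2(dba)3 (cat.), RuPhos (2-dicyclohexylphosphino-2',6'-diisopropoxybiphenyl, cat.), THF/NMP, 80 °C, Ar
Reagents that add atoms: none
Why: Lithiation of 2 between two methoxy groups (directed ortho-metalation) and transmetalation to zinc give arylzinc 4, and Negishi coupling with aryl iodide 1 on zerovalent palladium bearing a bulky dialkylbiarylphosphine, a catalyst class that tolerates four ortho substituents, should give the biaryl; both partners carry the same aryl group, so homocoupling of either one leads to the same product.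

Step 2
Reactants: 5 2,2',4,4',6,6'-hexamethoxybiphenyl
Product: 8 2,4,6-trimethoxy-3-(2,4,6-trimethoxyphenyl)phenol, via 3-lithiohexamethoxybiphenyl 6 (not isolated), via lithium aryltrimethoxyborate 7 (not isolated)
Conditions: n-BuLi (0.8 equiv), TMEDA, THF, 0 °C; B(OMe)3, –78 °C → rt; AcOH, 30% H2O2, 0 °C
Reagents that add atoms: hydrogen peroxide, OO
Why: Directed ortho-metalation can only occur at a C–H flanked by two methoxy groups (all four ring hydrogens are of this kind), and borylation followed by peroxide oxidation turns C–Li into C–OH; sub-stoichiometric n-BuLi limits double functionalisation, and the phenol should separate from recovered 5 by extraction into aqueous base.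

Step 3
Reactants: 8 2,4,6-trimethoxy-3-(2,4,6-trimethoxyphenyl)phenol (2.1 equiv); 9 2,6-dichloro-1,4-benzoquinone
Product: 11 2,6-bis(EF-oxy)-1,4-benzoquinone, via 2-chloro-6-(EF-oxy)-1,4-benzoquinone 10 (not isolated)
Conditions: Cs2CO3, DMF, –20 °C → rt, Ar, dark
Reagents that add atoms: none
Why: Twofold addition–elimination of the phenoxide at the chlorine-bearing carbons of the haloquinone (vinylogous acyl substitution) builds ring D symmetrically, and the phenoxide can bond only through oxygen because its ortho and para carbons are substituted.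

Step 4
Reactants: 11 2,6-bis(EF-oxy)-1,4-benzoquinone
Product: 12 2,6-bis(EF-oxy)benzene-1,4-diol
Conditions: Na2S2O4, THF/H2O, rt, Ar
Reagents that add atoms: none
Why: Dithionite reduction of a quinone to its hydroquinone is general and leaves aryl ethers untouched; the air-sensitive product should be carried on directly.

Step 5
Reactants: 12 2,6-bis(EF-oxy)benzene-1,4-diol
Product: 13 4-methoxy-2,6-bis(EF-oxy)phenol
Conditions: MeI (1.05 equiv), K2CO3 (1.1 equiv), degassed acetone, rt, Ar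
Reagents that add atoms: iodomethane, CI
Why: Williamson methylation should take the open C4 hydroxyl, because the C1 hydroxyl lies between two ortho aryloxy groups that shield it and hydrogen-bond to it.

Step 6
Reactants: 14 4-bromo-2,6-dimethoxyphenol
Product: 15 2-(benzyloxy)-5-bromo-1,3-dimethoxybenzene
Conditions: BnBr, K2CO3, DMF, 50 °C
Reagents that add atoms: benzyl bromide, BrCc1ccccc1
Why: Williamson benzylation of a phenol installs the one protecting group that can later be removed in the presence of methyl ethers.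

Step 7
Reactants: 15 2-(benzyloxy)-5-bromo-1,3-dimethoxybenzene
Product: 17 2-(benzyloxy)-5-iodo-1,3-dimethoxybenzene, via 4-benzyloxy-3,5-dimethoxyphenyllithium 16 (not isolated)
Conditions: n-BuLi, THF, –78 °C; I2, –78 °C → rt
Reagents that add atoms: iodine, II
Why: Bromine–lithium exchange at –78 °C is faster than benzylic deprotonation, and iodinolysis of the aryllithium gives the aryl iodide needed for oxidation to trivalent iodine.

Step 8
Reactants: 17 2-(benzyloxy)-5-iodo-1,3-dimethoxybenzene; 2 1,3,5-trimethoxybenzene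
Product: 19 [4-(benzyloxy)-3,5-dimethoxyphenyl](2,4,6-trimethoxyphenyl)iodonium tosylate, via hydroxy(tosyloxy)iodoarene 18 (not isolated)
Conditions: mCPBA, TsOH·H2O, MeCN, 40–55 °C; then 2, rt
Reagents that add atoms: p-toluenesulfonic acid, Cc1ccc(S(=O)(=O)O)cc1
Why: One-pot oxidation of the aryl iodide to a trivalent iodine tosylate followed by electrophilic substitution of the very electron-rich arene 2 is the standard synthesis of unsymmetrical diaryliodonium salts with a non-transferable 2,4,6-trimethoxyphenyl ligand.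

Step 9
Reactants: 13 4-methoxy-2,6-bis(EF-oxy)phenol; 19 [4-(benzyloxy)-3,5-dimethoxyphenyl](2,4,6-trimethoxyphenyl)iodonium tosylate
Product: 20 2-(benzyloxy)-1,3-dimethoxy-5-[4-methoxy-2,6-bis(EF-oxy)phenoxy]benzene
Conditions: t-BuOK (1.05 equiv), THF, 0 °C; then 19, rt → 40 °C
Reagents that add atoms: none
Why: In metal-free O-arylation with a diaryliodonium salt the phenoxide replaces tosylate on trivalent iodine and ligand coupling transfers the less electron-rich aryl group while the trimethoxyphenyl group leaves as its iodide, a process that tolerates 2,6-disubstituted phenols.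

Step 10
Reactants: 20 2-(benzyloxy)-1,3-dimethoxy-5-[4-methoxy-2,6-bis(EF-oxy)phenoxy]benzene
Product: 21 2,6-dimethoxy-4-[4-methoxy-2,6-bis(EF-oxy)phenoxy]phenol (hexameric phenol)
Conditions: H2 (1 atm), Pd/C (10% Pd on carbon), EtOAc/MeOH, rt
Reagents that add atoms: none
Why: Hydrogenolysis removes the benzyl ether alone, since methyl ethers, diaryl ethers and the biaryl bonds are inert to Pd/C and hydrogen.

Step 11
Reactants: 21 hexameric phenol (1.0 equiv); 9 2,6-dichloro-1,4-benzoquinone (1.2 equiv); 8 2,4,6-trimethoxy-3-(2,4,6-trimethoxyphenyl)phenol (1.5 equiv)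
Product: 23 2-(CDEF-oxy)-6-(EF-oxy)-1,4-benzoquinone, via 2-chloro-6-(CDEF-oxy)-1,4-benzoquinone 22 (not isolated)
Conditions: Cs2CO3, DMF/THF, –40 °C, 21 added slowly to 9; then 8, –40 °C → rt; AcOH quench; Ar, dark
Reagents that add atoms: none
Why: Each caesium phenoxide adds at a chlorine-bearing ring carbon of the quinone (C2, then C6), which is β to the C4 carbonyl, and the enolate expels chloride, so two addition–elimination events form the ring B C2–O and C6–O bonds and the quinone is restored after each. The closest known reaction type is the stepwise displacement of the halides of 2,6-dihalo-1,4-benzoquinones and 2,3-dichloro-1,4-naphthoquinone by alkoxides and phenoxides. No ring is closed and no stereocentre is formed. The step needs two different aryloxy groups, and substitution instead of conjugate addition at C3/C5: the first aryloxy group makes the quinone a vinylogous ester, so mono-adduct 22 should persist at –40 °C when 21 meets an excess of 9, and should take the second phenoxide only on warming. Both phenoxides have their ortho and para carbons substituted, so they can bond only through oxygen, and addition at a C–H carbon is reversible whereas loss of chloride is not. Quenching with acetic acid once 22 is consumed should prevent aryloxy exchange on the product from scrambling the two arms.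

Step 12
Reactants: 23 2-(CDEF-oxy)-6-(EF-oxy)-1,4-benzoquinone
Product: 24 2-(CDEF-oxy)-6-(EF-oxy)benzene-1,4-diol
Conditions: Na2S2O4, THF/H2O, rt, Ar
Reagents that add atoms: none
Why: Dithionite reduction of the quinone gives the ring B hydroquinone with its C1 and C4 oxygens in place and affects no other group.

Step 13
Reactants: 24 2-(CDEF-oxy)-6-(EF-oxy)benzene-1,4-diol
Product: 25 4-methoxy-2-(CDEF-oxy)-6-(EF-oxy)phenol
Conditions: MeI (1.05 equiv), K2CO3 (1.1 equiv), degassed acetone/DMF, rt, Ar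
Reagents that add atoms: iodomethane, CI
Why: As in step 5, Williamson methylation should go to the unhindered C4 hydroxyl, the C1 hydroxyl being buried between ring C and ring E.

Step 14
Reactants: 26 3,5-dimethoxyphenol
Product: 27 3,5-dimethoxyphenyl N-isopropylcarbamate
Conditions: i-PrNCO, Et3N (cat.), CH2Cl2, rt
Reagents that add atoms: isopropyl isocyanate, CC(C)N=C=O
Why: Base-catalysed addition of the phenol to the isocyanate gives the carbamate that serves as a removable ortho-directing group.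

Step 15
Reactants: 27 3,5-dimethoxyphenyl N-isopropylcarbamate
Product: 31 3,5-dimethoxy-2-(trimethylsilyl)phenyl N-isopropylcarbamate, via N-silyl carbamate 28 (not isolated), via ortho-lithiated N-silyl carbamate 29 (not isolated), via C-silylated N-silyl carbamate 30 (not isolated)
Conditions: TBSOTf, TMEDA, Et2O, 0 °C → rt; n-BuLi, TMEDA, –78 °C; TMSCl, –78 °C → rt; aq NaHSO4
Reagents that add atoms: chlorotrimethylsilane, C[Si](C)(C)Cl
Why: After transient N-silylation the O-carbamate, the strongest director present, steers ortho-lithiation to C2 (between the carbamate and a methoxy group) in a directed ortho-metalation; C-silylation and acidic work-up, which removes the N-silyl group, give the ortho-silyl carbamate.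

Step 16
Reactants: 31 3,5-dimethoxy-2-(trimethylsilyl)phenyl N-isopropylcarbamate
Product: 33 3,5-dimethoxy-2-(trimethylsilyl)phenyl trifluoromethanesulfonate, via 3,5-dimethoxy-2-(trimethylsilyl)phenol 32 (not isolated)
Conditions: DBU, Et2NH, MeCN, 40 °C; then PhNTf2, rt
Reagents that add atoms: N-phenylbis(trifluoromethanesulfonimide), O=S(=O)(N(c1ccccc1)S(=O)(=O)C(F)(F)F)C(F)(F)F
Why: Base-induced elimination of the N–H carbamate releases the phenoxide (the isocyanate is trapped by diethylamine as a urea) and triflation in the same pot gives the ortho-silylaryl triflate without protodesilylation.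

Step 17
Reactants: 25 4-methoxy-2-(CDEF-oxy)-6-(EF-oxy)phenol; 33 3,5-dimethoxy-2-(trimethylsilyl)phenyl trifluoromethanesulfonate (2 equiv)
Product: 35 1-(3,5-dimethoxyphenoxy)-4-methoxy-2-(CDEF-oxy)-6-(EF-oxy)benzene (tetracosa-O-methyl ether of the target), via 3,5-dimethoxybenzyne 34 (not isolated)
Conditions: CsF, MeCN/toluene, rt
Reagents that add atoms: none
Why: Fluoride-induced 1,2-elimination of 33 gives aryne 34, to which the hindered caesium phenoxide adds at the aryne carbon remote from the flanking methoxy group (inductive and distortion control), and protonation of the aryl anion leaves the 3,5-dimethoxyphenyl ether (aryne O-arylation of phenols).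

Step 18
Reactants: 35 tetracosa-O-methyl ether of the target
Product: 36 CNP0294555.0 (target)
Conditions: BBr3 (excess, about 3 equiv per OMe), CH2Cl2, –78 °C → rt; MeOH then H2O at 0 °C; isolation under Ar
Reagents that add atoms: none
Why: Lewis acid mediated cleavage of aryl methyl ethers by BBr3 removes all 24 methyl groups as bromomethane and leaves the diaryl ether and biaryl bonds intact, and hydrolysis of the aryl borates on work-up frees the phenols.

## Compound list

1 | 2-iodo-1,3,5-trimethoxybenzene | COc1cc(OC)c(I)c(OC)c1 | starting material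
2 | 1,3,5-trimethoxybenzene | COc1cc(OC)cc(OC)c1 | starting material
3 | 2,4,6-trimethoxyphenyllithium | [Li]c1c(OC)cc(OC)cc1OC | intermediate
4 | (2,4,6-trimethoxyphenyl)zinc chloride | Cl[Zn]c1c(OC)cc(OC)cc1OC | intermediate
5 | 2,2',4,4',6,6'-hexamethoxybiphenyl | COc1cc(OC)c(-c2c(OC)cc(OC)cc2OC)c(OC)c1 | intermediate
6 | 3-lithio-2,2',4,4',6,6'-hexamethoxybiphenyl | [Li]c1c(OC)cc(OC)c(-c2c(OC)cc(OC)cc2OC)c1OC | intermediate
7 | lithium trimethoxy[2,4,6-trimethoxy-3-(2,4,6-trimethoxyphenyl)phenyl]borate | [Li+].CO[B-](OC)(OC)c1c(OC)cc(OC)c(-c2c(OC)cc(OC)cc2OC)c1OC | intermediate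
8 | 2,4,6-trimethoxy-3-(2,4,6-trimethoxyphenyl)phenol | COc1cc(OC)c(-c2c(OC)cc(OC)cc2OC)c(OC)c1O | intermediate
9 | 2,6-dichloro-1,4-benzoquinone | O=C1C=C(Cl)C(=O)C(Cl)=C1 | starting material
10 | 2-chloro-6-(EF-oxy)-1,4-benzoquinone | O=C1C=C(Cl)C(=O)C(Oc2c(OC)cc(OC)c(-c3c(OC)cc(OC)cc3OC)c2OC)=C1 | intermediate
11 | 2,6-bis(EF-oxy)-1,4-benzoquinone | O=C1C=C(Oc2c(OC)cc(OC)c(-c3c(OC)cc(OC)cc3OC)c2OC)C(=O)C(Oc2c(OC)cc(OC)c(-c3c(OC)cc(OC)cc3OC)c2OC)=C1 | intermediate
12 | 2,6-bis(EF-oxy)benzene-1,4-diol | Oc1cc(Oc2c(OC)cc(OC)c(-c3c(OC)cc(OC)cc3OC)c2OC)c(O)c(Oc2c(OC)cc(OC)c(-c3c(OC)cc(OC)cc3OC)c2OC)c1 | intermediate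
13 | 4-methoxy-2,6-bis(EF-oxy)phenol | COc1cc(Oc2c(OC)cc(OC)c(-c3c(OC)cc(OC)cc3OC)c2OC)c(O)c(Oc2c(OC)cc(OC)c(-c3c(OC)cc(OC)cc3OC)c2OC)c1 | intermediate
14 | 4-bromo-2,6-dimethoxyphenol | COc1cc(Br)cc(OC)c1O | starting material
15 | 2-(benzyloxy)-5-bromo-1,3-dimethoxybenzene | COc1cc(Br)cc(OC)c1OCc1ccccc1 | intermediate
16 | [4-(benzyloxy)-3,5-dimethoxyphenyl]lithium | [Li]c1cc(OC)c(OCc2ccccc2)c(OC)c1 | intermediate
17 | 2-(benzyloxy)-5-iodo-1,3-dimethoxybenzene | COc1cc(I)cc(OC)c1OCc1ccccc1 | intermediate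
18 | [4-(benzyloxy)-3,5-dimethoxyphenyl](hydroxy)(tosyloxy)iodane | Cc1ccc(S(=O)(=O)OI(O)c2cc(OC)c(OCc3ccccc3)c(OC)c2)cc1 | intermediate
19 | [4-(benzyloxy)-3,5-dimethoxyphenyl](2,4,6-trimethoxyphenyl)iodonium tosylate | COc1cc(OC)c([I+]c2cc(OC)c(OCc3ccccc3)c(OC)c2)c(OC)c1.Cc1ccc(S(=O)(=O)[O-])cc1 | intermediate
20 | 2-(benzyloxy)-1,3-dimethoxy-5-[4-methoxy-2,6-bis(EF-oxy)phenoxy]benzene | COc1cc(Oc2c(Oc3c(OC)cc(OC)c(-c4c(OC)cc(OC)cc4OC)c3OC)cc(OC)cc2Oc2c(OC)cc(OC)c(-c3c(OC)cc(OC)cc3OC)c2OC)cc(OC)c1OCc1ccccc1 | intermediate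
21 | 2,6-dimethoxy-4-[4-methoxy-2,6-bis(EF-oxy)phenoxy]phenol (hexameric phenol) | Oc1c(OC)cc(Oc2c(Oc3c(OC)cc(OC)c(-c4c(OC)cc(OC)cc4OC)c3OC)cc(OC)cc2Oc2c(OC)cc(OC)c(-c3c(OC)cc(OC)cc3OC)c2OC)cc1OC | intermediate
22 | 2-chloro-6-(CDEF-oxy)-1,4-benzoquinone | O=C1C=C(Cl)C(=O)C(Oc2c(OC)cc(Oc3c(Oc4c(OC)cc(OC)c(-c5c(OC)cc(OC)cc5OC)c4OC)cc(OC)cc3Oc3c(OC)cc(OC)c(-c4c(OC)cc(OC)cc4OC)c3OC)cc2OC)=C1 | intermediate
23 | 2-(CDEF-oxy)-6-(EF-oxy)-1,4-benzoquinone | O=C1C=C(Oc2c(OC)cc(Oc3c(Oc4c(OC)cc(OC)c(-c5c(OC)cc(OC)cc5OC)c4OC)cc(OC)cc3Oc3c(OC)cc(OC)c(-c4c(OC)cc(OC)cc4OC)c3OC)cc2OC)C(=O)C(Oc2c(OC)cc(OC)c(-c3c(OC)cc(OC)cc3OC)c2OC)=C1 | intermediate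
24 | 2-(CDEF-oxy)-6-(EF-oxy)benzene-1,4-diol | Oc1cc(Oc2c(OC)cc(Oc3c(Oc4c(OC)cc(OC)c(-c5c(OC)cc(OC)cc5OC)c4OC)cc(OC)cc3Oc3c(OC)cc(OC)c(-c4c(OC)cc(OC)cc4OC)c3OC)cc2OC)c(O)c(Oc2c(OC)cc(OC)c(-c3c(OC)cc(OC)cc3OC)c2OC)c1 | intermediate
25 | 4-methoxy-2-(CDEF-oxy)-6-(EF-oxy)phenol | COc1cc(Oc2c(OC)cc(Oc3c(Oc4c(OC)cc(OC)c(-c5c(OC)cc(OC)cc5OC)c4OC)cc(OC)cc3Oc3c(OC)cc(OC)c(-c4c(OC)cc(OC)cc4OC)c3OC)cc2OC)c(O)c(Oc2c(OC)cc(OC)c(-c3c(OC)cc(OC)cc3OC)c2OC)c1 | intermediate
26 | 3,5-dimethoxyphenol | COc1cc(O)cc(OC)c1 | starting material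
27 | 3,5-dimethoxyphenyl N-isopropylcarbamate | CC(C)NC(=O)Oc1cc(OC)cc(OC)c1 | intermediate
28 | 3,5-dimethoxyphenyl N-(tert-butyldimethylsilyl)-N-isopropylcarbamate | CC(C)N(C(=O)Oc1cc(OC)cc(OC)c1)[Si](C)(C)C(C)(C)C | intermediate
29 | 2-lithio-3,5-dimethoxyphenyl N-(tert-butyldimethylsilyl)-N-isopropylcarbamate | CC(C)N(C(=O)Oc1cc(OC)cc(OC)c1[Li])[Si](C)(C)C(C)(C)C | intermediate
30 | 3,5-dimethoxy-2-(trimethylsilyl)phenyl N-(tert-butyldimethylsilyl)-N-isopropylcarbamate | CC(C)N(C(=O)Oc1cc(OC)cc(OC)c1[Si](C)(C)C)[Si](C)(C)C(C)(C)C | intermediate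
31 | 3,5-dimethoxy-2-(trimethylsilyl)phenyl N-isopropylcarbamate | CC(C)NC(=O)Oc1cc(OC)cc(OC)c1[Si](C)(C)C | intermediate
32 | 3,5-dimethoxy-2-(trimethylsilyl)phenol | COc1cc(O)c([Si](C)(C)C)c(OC)c1 | intermediate
33 | 3,5-dimethoxy-2-(trimethylsilyl)phenyl trifluoromethanesulfonate | COc1cc(OS(=O)(=O)C(F)(F)F)c([Si](C)(C)C)c(OC)c1 | intermediate
34 | 3,5-dimethoxybenzyne (1,2-didehydro-3,5-dimethoxybenzene) | COC1=CC(OC)=CC#C1 | intermediate
35 | 1-(3,5-dimethoxyphenoxy)-4-methoxy-2-(CDEF-oxy)-6-(EF-oxy)benzene (tetracosa-O-methyl ether of the target) | COc1cc(OC)cc(Oc2c(Oc3c(OC)cc(Oc4c(Oc5c(OC)cc(OC)c(-c6c(OC)cc(OC)cc6OC)c5OC)cc(OC)cc4Oc4c(OC)cc(OC)c(-c5c(OC)cc(OC)cc5OC)c4OC)cc3OC)cc(OC)cc2Oc2c(OC)cc(OC)c(-c3c(OC)cc(OC)cc3OC)c2OC)c1 | intermediate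
36 | CNP0294555.0 | Oc1cc(O)cc(Oc2c(Oc3c(O)cc(Oc4c(Oc5c(O)cc(O)c(-c6c(O)cc(O)cc6O)c5O)cc(O)cc4Oc4c(O)cc(O)c(-c5c(O)cc(O)cc5O)c4O)cc3O)cc(O)cc2Oc2c(O)cc(O)c(-c3c(O)cc(O)cc3O)c2O)c1 | target

## Step count and risks

Total step count: 18. Longest linear sequence: 12 steps (steps 1, 2, 3, 4, 5, 9, 10, 11, 12, 13, 17, 18).

**Step 11 (key step).** What may go wrong: electron transfer from the very electron-rich phenoxides to the quinone may consume both partners; double substitution by the first phenol, or aryloxy exchange on the product, may scramble the two arms. Excess 9 is harmless, because with 8 it gives 11, which re-enters at step 4.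

The fallback sets out from 21 and 8 and replaces the quinone by an aldehyde-activated arene. Commercial 2,6-difluoro-4-methoxybenzaldehyde would take 21 by SNAr ortho to the formyl group (Cs2CO3, DMF, 60 °C) to give 2-fluoro-4-methoxy-6-(CDEF-oxy)benzaldehyde F1. A second SNAr with 8 (Cs2CO3, DMF, 100 °C) would give 4-methoxy-2-(CDEF-oxy)-6-(EF-oxy)benzaldehyde F2. Baeyer–Villiger (Dakin-type) oxidation with mCPBA would turn the formyl group into the aryl formate 4-methoxy-2-(CDEF-oxy)-6-(EF-oxy)phenyl formate F3. Methanolysis (K2CO3, MeOH) would release phenol 25, where the route is rejoined; steps 12 and 13 then fall away.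

**Step 17.** What may go wrong: capture of the aryne by the buried phenoxide may be slower than aryne self-reaction or reaction with the solvent, leaving 25 unchanged.

The fallback sets out from 25 and uses ligand coupling on trivalent iodine instead of an aryne. Commercial 1-iodo-3,5-dimethoxybenzene would be oxidised (mCPBA, TsOH·H2O, MeCN) and coupled with 2 to give (3,5-dimethoxyphenyl)(2,4,6-trimethoxyphenyl)iodonium tosylate F4. The potassium phenoxide of 25 (t-BuOK, THF, rt → 40 °C) would then be arylated by F4 as in step 9, giving 35, where the route is rejoined.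

**Step 18.** What may go wrong: cleavage of 24 ethers may stop at partly methylated mixtures, and the free polyphenol may oxidise in air during isolation.

The fallback sets out from 35 and isolates the product as a protected derivative. After the BBr3 treatment the crude polyphenol would be acetylated in the same flask (Ac2O, pyridine, DMAP) to the tetracosaacetate of the target F5. F5 is stable and can be purified on silica, with partly methylated fractions returned to BBr3. Deacetylation of F5 (catalytic NaOMe, MeOH, 0 °C, Ar; acidic resin) would give 36, where the route is rejoined.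

## Further compounds

F1 | step 11 | 2-fluoro-4-methoxy-6-(CDEF-oxy)benzaldehyde | COc1cc(F)c(C=O)c(Oc2c(OC)cc(Oc3c(Oc4c(OC)cc(OC)c(-c5c(OC)cc(OC)cc5OC)c4OC)cc(OC)cc3Oc3c(OC)cc(OC)c(-c4c(OC)cc(OC)cc4OC)c3OC)cc2OC)c1
F2 | step 11 | 4-methoxy-2-(CDEF-oxy)-6-(EF-oxy)benzaldehyde | COc1cc(Oc2c(OC)cc(OC)c(-c3c(OC)cc(OC)cc3OC)c2OC)c(C=O)c(Oc2c(OC)cc(Oc3c(Oc4c(OC)cc(OC)c(-c5c(OC)cc(OC)cc5OC)c4OC)cc(OC)cc3Oc3c(OC)cc(OC)c(-c4c(OC)cc(OC)cc4OC)c3OC)cc2OC)c1
F3 | step 11 | 4-methoxy-2-(CDEF-oxy)-6-(EF-oxy)phenyl formate | COc1cc(Oc2c(OC)cc(OC)c(-c3c(OC)cc(OC)cc3OC)c2OC)c(OC=O)c(Oc2c(OC)cc(Oc3c(Oc4c(OC)cc(OC)c(-c5c(OC)cc(OC)cc5OC)c4OC)cc(OC)cc3Oc3c(OC)cc(OC)c(-c4c(OC)cc(OC)cc4OC)c3OC)cc2OC)c1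
F4 | step 17 | (3,5-dimethoxyphenyl)(2,4,6-trimethoxyphenyl)iodonium tosylate | COc1cc(OC)cc([I+]c2c(OC)cc(OC)cc2OC)c1.Cc1ccc(S(=O)(=O)[O-])cc1
F5 | step 18 | tetracosaacetate of the target | CC(=O)Oc1cc(OC(C)=O)cc(Oc2c(Oc3c(OC(C)=O)cc(Oc4c(Oc5c(OC(C)=O)cc(OC(C)=O)c(-c6c(OC(C)=O)cc(OC(C)=O)cc6OC(C)=O)c5OC(C)=O)cc(OC(C)=O)cc4Oc4c(OC(C)=O)cc(OC(C)=O)c(-c5c(OC(C)=O)cc(OC(C)=O)cc5OC(C)=O)c4OC(C)=O)cc3OC(C)=O)cc(OC(C)=O)cc2Oc2c(OC(C)=O)cc(OC(C)=O)c(-c3c(OC(C)=O)cc(OC(C)=O)cc3OC(C)=O)c2OC(C)=O)c1
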